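**Plan**

- Retrosynthesis: the C3 carbinol goes back to a ketone, then the C4–Br bond and the C1–CH3 bond are removed, which leads to a spiro vinylogous ester. The two bonds C6–C11 and C6–C7 are then cut together, leaving the isobutyl vinylogous ester of dimedone and an open five-carbon tribromide.
- Enabling feature: ring B is the spiro atom C6 plus the chain C7–C8–C9(Me)=C10(Br)–C11, and both chain ends are CH2 groups on C6. Its tetrasubstituted alkene, with the two CH2 arms cis and bromine already on C10, is the C3=C4 alkene of 3-bromo-4-methyl-5,6-dihydro-2H-pyran-2-one, so the chain can be made with fixed geometry as a 1,5-dielectrophile.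
- Forward order: ring A is bought as dimedone. The lactone is brominated, reduced and converted into the tribromide. Ring B is closed on C6 in one flask by two enolate alkylations. Methyl addition with carbonyl transposition, C4 bromination and ketone reduction finish ring A.
- Stereochemistry: C6 comes from enantioface-selective ring closure in a chiral lithium amide aggregate. C4 comes from bromination of the silyl dienol ether with separation of epimers. C3 comes from a catalyst-controlled CBS reduction that places OH trans to Br.

Key step: step 5

**Assumptions**

- Numbering: ring A is C1(Me)=C2–C3(OH)–C4(Br)–C5(Me2)–C6(spiro) and ring B is C6–C7–C8–C9(Me)=C10(Br)–C11; all spiro intermediates are named with these numbers.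
- Step 5: the sense of induction of the lithium amide cannot be derived from a reliable model; the (R,R)-amide is taken to give (6R)-10, and if it gives the mirror image the (S,S)-amide takes its place.
- Step 9: the C4 side of the ketone (equatorial bromine eclipsing the carbonyl) is taken as the large group of the CBS model, which makes the (R)-catalyst the one that delivers hydride cis to bromine.

**Route**

Step 1
Reactants: 1 dimedone (5,5-dimethylcyclohexane-1,3-dione); 2 2-methylpropan-1-ol
Product: 3 3-(2-methylpropoxy)-5,5-dimethylcyclohex-2-en-1-one
Conditions: TsOH·H2O (cat.), toluene, reflux, Dean–Stark trap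
Reagents that add atoms: none
Why: Acid-catalysed enol etherification of a symmetric cyclic 1,3-diketone with a primary alcohol under azeotropic removal of water (vinylogous esterification) can give only this one vinylogous ester.

Step 2
Reactants: 4 4-methyl-5,6-dihydro-2H-pyran-2-one
Product: 6 3-bromo-4-methyl-5,6-dihydro-2H-pyran-2-one, via trans-3,4-dibromo-4-methyloxan-2-one 5 (not isolated)
Conditions: Br2, CH2Cl2, 0 °C to rt; then Et3N, 0 °C to rt
Reagents that add atoms: bromine, BrBr
Why: Anti addition of bromine to the enoate alkene followed by amine-induced dehydrobromination through the ester enolate (bromination–dehydrobromination, E1cB) is the standard α-bromination of unsaturated δ-lactones, and only the C3 hydrogen is acidic enough for Et3N.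

Step 3
Reactants: 6 3-bromo-4-methyl-5,6-dihydro-2H-pyran-2-one
Product: 7 (E)-2-bromo-3-methylpent-2-ene-1,5-diol (the two CH2 arms cis)
Conditions: i-Bu2AlH (4 equiv), CH2Cl2, −78 to 0 °C; aq. potassium sodium tartrate
Reagents that add atoms: none
Why: Hydride reduction of a lactone to the diol with excess i-Bu2AlH goes through the lactol by 1,2-addition only, so the vinyl bromide survives and the alkene geometry fixed by the ring is carried into the open chain.

Step 4
Reactants: 7 (E)-2-bromo-3-methylpent-2-ene-1,5-diol
Product: 8 (E)-1,2,5-tribromo-3-methylpent-2-ene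
Conditions: CBr4 (2.6 equiv), PPh3 (2.6 equiv), CH2Cl2, 0 °C
Reagents that add atoms: tetrabromomethane, BrC(Br)(Br)Br
Why: The Appel reaction converts both primary hydroxyls into bromides by SN2 displacement of the alkoxyphosphonium ions under neutral conditions, which leaves the tetrasubstituted alkene and its geometry untouched; excess reagent activates both hydroxyls quickly so that cyclic ether formation is outrun.

Step 5
Reactants: 3 3-(2-methylpropoxy)-5,5-dimethylcyclohex-2-en-1-one; 8 (E)-1,2,5-tribromo-3-methylpent-2-ene
Product: 10 (6R)-10-bromo-3-(2-methylpropoxy)-5,5,9-trimethylspiro[5.5]undeca-2,9-dien-1-one, via monoalkylated ketone 9 (not isolated)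
Conditions: LiN(i-Pr)2 (1.05 equiv), THF, −78 °C; 8, −78 to −50 °C; then lithium (R,R)-bis(1-phenylethyl)amide (2.2 equiv, from the amine and n-BuLi), LiCl, −78 to −20 °C
Reagents that add atoms: none
Why: Proposed new method: LiN(i-Pr)2 removes the only kinetically accessible proton of 3 (α′, at C6; the vinylogous ester blocks the other side) and the cross-conjugated lithium enolate displaces the allylic bromide of 8 by SN2 to form C6–C11 and give 9, after which the chiral amide removes the remaining C6–H, erasing the first stereocentre, and the planar enolate displaces the tethered primary bromide to form C6–C7 and the quaternary spiro centre. The closest known reaction types are the α′,α′-dialkylation (spiroannulation) of cyclic vinylogous esters with dihalides and the enantioselective alkylation of lithium enolates held in mixed aggregates with chiral lithium amides; their combination in a ring closure that sets a quaternary centre is untested. Ring B closes in the 6-exo-tet mode with the enolate carbon as nucleophile, which is why C-alkylation should win over the eight-membered O-alkylation. C6 is the only new stereocentre and is controlled by the (R,R)-amide bound in the enolate aggregate, which must shield one enantiotopic enolate face because the enolate itself is achiral. The step needs chemoselectivity among three C–Br bonds (allylic, then primary, vinylic inert; secured by their intrinsic SN2 reactivity), a cis disposition of the two CH2 arms (secured by the lactone origin of the alkene) and suppression of racemic background closure (secured by keeping the first alkylation cold so that 9 is not enolised before the chiral base is present).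

Step 6
Reactants: 10 (6R)-10-bromo-3-(2-methylpropoxy)-5,5,9-trimethylspiro[5.5]undeca-2,9-dien-1-one
Product: 12 (6R)-10-bromo-1,5,5,9-tetramethylspiro[5.5]undeca-1,9-dien-3-one, via tertiary allylic alcohol 11 (not isolated)
Conditions: MeLi, CeCl3 (anhydrous), THF, −78 to 0 °C; then 1 M HCl, rt
Reagents that add atoms: methyllithium, [Li]C
Why: The weakly basic organocerium reagent adds 1,2 to the hindered carbonyl next to the spiro centre without deprotonating C4 or touching the vinyl bromide, and aqueous acid hydrolyses the enol ether and dehydrates the β-hydroxy ketone (Stork–Danheiser transposition), so that C1 carries the methyl group and C3 the carbonyl.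

Step 7
Reactants: 12 (6R)-10-bromo-1,5,5,9-tetramethylspiro[5.5]undeca-1,9-dien-3-one
Product: 13 [(6S)-10-bromo-1,5,5,9-tetramethylspiro[5.5]undeca-1,3,9-trien-3-yl]oxy(trimethyl)silane
Conditions: LiN(i-Pr)2, THF, −78 °C; Me3SiCl, −78 to 0 °C; pentane, cold aq. NaHCO3
Reagents that add atoms: chlorotrimethylsilane, C[Si](C)(C)Cl
Why: Kinetic enolate formation from an isophorone-type enone with LiN(i-Pr)2 at −78 °C takes the α′ hydrogen at C4 and not a γ hydrogen, and O-silylation traps the cross-conjugated enolate as the 2-silyloxy diene.

Step 8
Reactants: 13 [(6S)-10-bromo-1,5,5,9-tetramethylspiro[5.5]undeca-1,3,9-trien-3-yl]oxy(trimethyl)silane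
Product: 14 (4S,6S)-4,10-dibromo-1,5,5,9-tetramethylspiro[5.5]undeca-1,9-dien-3-one
Conditions: N-bromosuccinimide, THF, −78 °C; SiO2 chromatography to separate the C4 epimers
Reagents that add atoms: N-bromosuccinimide, O=C1CCC(=O)N1Br
Why: Electrophilic α-bromination of a silyl enol ether occurs at the enol ether carbon C4 much faster than at the deactivated ring B bromoalkene, and C4 is set by bromine delivery anti to the pseudoaxial C5 methyl of the reacting half-chair; because the spiro centre distinguishes the two half-chairs only weakly, both epimers are expected and the (4S) epimer (Br cis to C11) is isolated by chromatography.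

Step 9
Reactants: 14 (4S,6S)-4,10-dibromo-1,5,5,9-tetramethylspiro[5.5]undeca-1,9-dien-3-one
Product: 15 (3S,4S,6S)-4,10-dibromo-1,5,5,9-tetramethylspiro[5.5]undeca-1,9-dien-3-ol
Conditions: (3aR)-1-methyl-3,3-diphenyltetrahydro-1H,3H-pyrrolo[1,2-c][1,3,2]oxazaborole [(R)-Me-CBS, 20 mol %], catecholborane, toluene, −78 °C; MeOH, pH 7 buffer
Reagents that add atoms: none
Why: In the Corey–Bakshi–Shibata reduction the catalyst boron should bind the carbonyl lone pair on the C2–H side (the C4 side is blocked by the equatorial bromine) and deliver hydride to the face cis to bromine, which sets (3S) with OH trans to Br under catalyst control, while catecholborane at −78 °C reduces 1,2 only and the neutral work-up avoids epoxide formation.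

**Compound list**

1 | dimedone (5,5-dimethylcyclohexane-1,3-dione) | CC1(C)CC(=O)CC(=O)C1 | starting material
2 | 2-methylpropan-1-ol | CC(C)CO | starting material
3 | 3-(2-methylpropoxy)-5,5-dimethylcyclohex-2-en-1-one | CC(C)COC1=CC(=O)CC(C)(C)C1 | intermediate
4 | 4-methyl-5,6-dihydro-2H-pyran-2-one | CC1=CC(=O)OCC1 | starting material
5 | trans-3,4-dibromo-4-methyloxan-2-one (racemic; (3S,4S) drawn) | C[C@]1(Br)CCOC(=O)[C@@H]1Br | intermediate (not isolated)
6 | 3-bromo-4-methyl-5,6-dihydro-2H-pyran-2-one | CC1=C(Br)C(=O)OCC1 | intermediate
7 | (E)-2-bromo-3-methylpent-2-ene-1,5-diol | OC/C(Br)=C(/C)CCO | intermediate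
8 | (E)-1,2,5-tribromo-3-methylpent-2-ene | BrC/C(Br)=C(/C)CCBr | intermediate
9 | 6-[(2E)-2,5-dibromo-3-methylpent-2-en-1-yl]-3-(2-methylpropoxy)-5,5-dimethylcyclohex-2-en-1-one (racemic) | O=C1C=C(OCC(C)C)CC(C)(C)C1C/C(Br)=C(/C)CCBr | intermediate (not isolated)
10 | (6R)-10-bromo-3-(2-methylpropoxy)-5,5,9-trimethylspiro[5.5]undeca-2,9-dien-1-one | O=C1C=C(OCC(C)C)CC(C)(C)[C@]12CCC(C)=C(Br)C2 | intermediate
11 | (6R)-10-bromo-1,5,5,9-tetramethyl-3-(2-methylpropoxy)spiro[5.5]undeca-2,9-dien-1-ol (both C1 epimers) | CC1(O)C=C(OCC(C)C)CC(C)(C)[C@]12CCC(C)=C(Br)C2 | intermediate (not isolated)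
12 | (6R)-10-bromo-1,5,5,9-tetramethylspiro[5.5]undeca-1,9-dien-3-one | CC1=CC(=O)CC(C)(C)[C@]12CCC(C)=C(Br)C2 | intermediate
13 | [(6S)-10-bromo-1,5,5,9-tetramethylspiro[5.5]undeca-1,3,9-trien-3-yl]oxy(trimethyl)silane | CC1=CC(O[Si](C)(C)C)=CC(C)(C)[C@]12CCC(C)=C(Br)C2 | intermediate
14 | (4S,6S)-4,10-dibromo-1,5,5,9-tetramethylspiro[5.5]undeca-1,9-dien-3-one | CC1=CC(=O)[C@@H](Br)C(C)(C)[C@]12CCC(C)=C(Br)C2 | intermediate
15 | (3S,4S,6S)-4,10-dibromo-1,5,5,9-tetramethylspiro[5.5]undeca-1,9-dien-3-ol | CC1=C[C@H](O)[C@@H](Br)C(C)(C)[C@]12CCC(C)=C(Br)C2 | target

**Step count**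

Total: 9 steps. Longest linear sequence: 8 steps (4 to 15, steps 2 to 9); the dimedone branch joins at step 5 after one step.

**Steps most likely to fail**

1. Step 5 (proposed new method). The ring closure may show too little enantioface discrimination if the chiral amide is not held on the hindered enolate. Proton transfer between the enolate of 3 and 9 before the chiral base is added would open a racemic background closure, and base-induced elimination of the primary bromide may compete as the mixture warms.
Fallback: it sets out from 3 and 8 and uses only known chemistry. LiN(i-Pr)2 alone (2.2 equiv in two portions, THF, −78 to 0 °C) performs the established α′,α′-dialkylation of the cyclic vinylogous ester through 9 and should give racemic 10-bromo-3-(2-methylpropoxy)-5,5,9-trimethylspiro[5.5]undeca-2,9-dien-1-one F1. Preparative chromatography on a chiral stationary phase (cellulose tris(3,5-dimethylphenylcarbamate), hexane/2-propanol) resolves it. The (6R) enantiomer is 10, where the route is rejoined before step 6, and the (6S) enantiomer F2 is set aside. The assignment would be secured later by anomalous-dispersion X-ray analysis of a crystalline dibromide such as 15.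

2. Step 8. Bromine transfer to C4 may show poor facial selectivity, since both faces carry a C5 methyl and the spiro centre biases the ring conformers only weakly.
Fallback: it sets out from 13, whose bromination delivers beside 14 the epimer (4R,6S)-4,10-dibromo-1,5,5,9-tetramethylspiro[5.5]undeca-1,9-dien-3-one F3. F3 is treated with LiN(SiMe3)2 in THF at −78 °C, which removes the acidic C4 hydrogen and gives the lithium bromo dienolate F4. Kinetic protonation with AcOH at −78 °C then sets C4 by the face of proton delivery instead of bromine delivery, so a facial preference that worked against 14 in the bromination works for it here. The mixture is separated, remaining F3 is cycled again, and the route is rejoined at 14.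

3. Step 9. Catalyst control may fail against the substrate's preference for hydride delivery anti to the axial C5 methyl, which leads to the cis bromohydrin, or the large/small assignment in the CBS model may be reversed.
Fallback: it sets out from 14 and sets C3 by invertive substitution instead of by face-selective hydride delivery. Substrate-controlled 1,2-reduction with i-Bu2AlH (toluene, −78 °C) should give the cis bromohydrin (3R,4S,6S)-4,10-dibromo-1,5,5,9-tetramethylspiro[5.5]undeca-1,9-dien-3-ol F5. Mitsunobu inversion (PPh3, diisopropyl azodicarboxylate, 4-nitrobenzoic acid, toluene, 0 °C to rt) gives the (3S) ester, (3S,4S,6S)-4,10-dibromo-1,5,5,9-tetramethylspiro[5.5]undeca-1,9-dien-3-yl 4-nitrobenzoate F6. The leaving group is cis to bromine, so neither bromine participation nor epoxide formation can intervene, and SN2′ attack at the fully substituted C1 is blocked. Brief methanolysis (K2CO3, MeOH, 0 °C) then releases 15, where the route ends.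

Further compounds
F1 | step 5 | racemic 10-bromo-3-(2-methylpropoxy)-5,5,9-trimethylspiro[5.5]undeca-2,9-dien-1-one | O=C1C=C(OCC(C)C)CC(C)(C)C12CCC(C)=C(Br)C2
F2 | step 5 | (6S)-10-bromo-3-(2-methylpropoxy)-5,5,9-trimethylspiro[5.5]undeca-2,9-dien-1-one | O=C1C=C(OCC(C)C)CC(C)(C)[C@@]12CCC(C)=C(Br)C2
F3 | step 8 | (4R,6S)-4,10-dibromo-1,5,5,9-tetramethylspiro[5.5]undeca-1,9-dien-3-one | CC1=CC(=O)[C@H](Br)C(C)(C)[C@]12CCC(C)=C(Br)C2
F4 | step 8 | lithium (6S)-4,10-dibromo-1,5,5,9-tetramethylspiro[5.5]undeca-1,3,9-trien-3-olate | [Li+].CC1=CC([O-])=C(Br)C(C)(C)[C@]12CCC(C)=C(Br)C2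
F5 | step 9 | (3R,4S,6S)-4,10-dibromo-1,5,5,9-tetramethylspiro[5.5]undeca-1,9-dien-3-ol | CC1=C[C@@H](O)[C@@H](Br)C(C)(C)[C@]12CCC(C)=C(Br)C2
F6 | step 9 | (3S,4S,6S)-4,10-dibromo-1,5,5,9-tetramethylspiro[5.5]undeca-1,9-dien-3-yl 4-nitrobenzoate | CC1=C[C@H](OC(=O)c3ccc(cc3)[N+](=O)[O-])[C@@H](Br)C(C)(C)[C@]12CCC(C)=C(Br)C2
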